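**Retrosynthetic overview**
- The target is disconnected at C3 into a C3 enal plus an ethyl nucleophile (catalytic asymmetric diethylzinc addition), with the C7 oxygen carried as a triethylsilyl ether until the end.
- The C6–C7 bond and both of its stereocentres come from a new, metal-free, acid-catalysed syn-selective vinylogous Mukaiyama aldol between a C7–C14 trienal and the silyl dienol ether of (E)-2-methylpent-2-enal.
- The trienal comes from two successive E-selective Wittig homologations of (S)-2-methyl-4-phenylbut-3-enal with 2-(triphenylphosphoranylidene)propanal.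
- That aldehyde, which carries the first stereocentre (C12), comes from organocatalytic SOMO α-vinylation of propanal with potassium (E)-styryltrifluoroborate.
- No ring is formed; the phenyl ring arrives with the styrylborate.

Assumption: the target SMILES is read as (3R,4E,6S,7R,8E,10E,12S,13E), and each catalyst antipode named is the one predicted by its accepted facial model (the opposite antipode, equally available, would be used if a model failed).
Convention: positions are given in target numbering (C1 = CH3 of the ethyl group, C14 = CHPh).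

**Step 1**
Reactants: 1 propanal; 2 potassium (E)-styryltrifluoroborate
Product: 3 (2S,3E)-2-methyl-4-phenylbut-3-enal
Conditions: (2R,5R)-5-benzyl-2-tert-butyl-3-methylimidazolidin-4-one·CF3CO2H (20 mol %), (NH4)2Ce(NO3)6 (2.5 equiv), NaHCO3, H2O, DME, −50 °C, 24 h; cold work-up, short silica plug, used the same day
Reagents that add atoms: none
Why: Organo-SOMO α-vinylation, in which the enamine of 1 is oxidised by tetravalent cerium to a radical cation whose Si face is shielded by the catalyst benzyl group, so the styrylborate adds to the Re face and a second oxidation with loss of BF3 restores the E-alkene, setting C12 as S.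

**Step 2**
Reactants: 3 (2S,3E)-2-methyl-4-phenylbut-3-enal; 4 2-(triphenylphosphoranylidene)propanal
Product: 5 (2E,4S,5E)-2,4-dimethyl-6-phenylhexa-2,5-dienal
Conditions: 4 (1.1 equiv), PhMe, 60 °C, 16 h
Reagents that add atoms: none
Why: Wittig olefination with a formyl-stabilised ylide is E-selective and needs no added base, so the α-stereocentre of 3 is carried through, and the saturated aldehyde 3 reacts much faster than the product enal 5.

**Step 3**
Reactants: 5 (2E,4S,5E)-2,4-dimethyl-6-phenylhexa-2,5-dienal; 4 2-(triphenylphosphoranylidene)propanal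
Product: 6 (2E,4E,6S,7E)-2,4,6-trimethyl-8-phenylocta-2,4,7-trienal
Conditions: 4 (1.5 equiv), PhMe, 90 °C, 24 h
Reagents that add atoms: none
Why: A second Wittig olefination with the same stabilised ylide gives the (E,E)-2,4-dimethyl dienal unit under thermodynamic control of the oxaphosphetane, and the weakly basic ylide leaves the C12 stereocentre untouched.

**Step 4**
Reactants: 7 (E)-2-methylpent-2-enal
Product: 8 triethyl{[(1E,3E)-2-methylpenta-1,3-dien-1-yl]oxy}silane
Conditions: TESOTf (1.1 equiv), Et3N (1.5 equiv), Et2O, 0 °C to rt; distilled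
Reagents that add atoms: triethylsilyl trifluoromethanesulfonate (TESOTf), CC[Si](CC)(CC)OS(=O)(=O)C(F)(F)F
Why: Soft enolisation with silyl triflate and amine of an enal that has no α′-hydrogen can only remove a γ-hydrogen, so O-silylation gives the extended 1-silyloxy-1,3-diene (mainly 1E,3E) and no stereocentre is formed.

**Step 5**
Reactants: 6 (2E,4E,6S,7E)-2,4,6-trimethyl-8-phenylocta-2,4,7-trienal; 8 triethyl{[(1E,3E)-2-methylpenta-1,3-dien-1-yl]oxy}silane
Product: 9 (2E,4S,5R,6E,8E,10S,11E)-2,4,6,8,10-pentamethyl-12-phenyl-5-(triethylsilyloxy)dodeca-2,6,8,11-tetraenal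
Conditions: (S,S)-IDPi (BINOL-derived imidodiphosphorimidate Brønsted acid, N-triflyl core, 3,3′-diaryl; 2 mol %), 8 (1.2 equiv, slow addition), PhMe/pentane, 3 Å MS, −78 to −60 °C, 48 h; then Et3N
Reagents that add atoms: none
Why: Proposed new method: an IDPi-catalysed γ- and syn-selective vinylogous Mukaiyama aldol of an aldehyde-derived silyl dienol ether with an α-branched polyenal, in which 8 silylates the acid to an Et3Si+/IDPi− ion pair that O-silylates 6 inside the confined chiral anion, the terminal γ-carbon of 8 (largest HOMO coefficient; α-attack is blocked by the 2-methyl group) adds to the Re face of the aldehyde through an open antiperiplanar transition state (syn, as in Lewis acid crotylsilane additions) from the s-trans diene (hence the E-enal), and the silyl group ends on the C7 oxygen, giving C6 as S and C7 as R; the closest known reactions are disulfonimide- and IDPi-catalysed Mukaiyama and vinylogous Mukaiyama aldol reactions of ester-derived silyl dienolates and of simple aldehyde enol silanes, and boron Lewis acid-promoted vinylogous aldol reactions of aldehyde-derived dienol ethers.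

**Step 6**
Reactants: 9 (2E,4S,5R,6E,8E,10S,11E)-2,4,6,8,10-pentamethyl-12-phenyl-5-(triethylsilyloxy)dodeca-2,6,8,11-tetraenal
Product: 12 (3R,4E,6S,7R,8E,10E,12S,13E)-4,6,8,10,12-pentamethyl-14-phenyltetradeca-4,8,10,13-tetraene-3,7-diol, via ethylzinc alkoxide of the C3 alcohol 10 (not isolated), via C7 triethylsilyl ether of the target 11 (not isolated)
Conditions: Et2Zn (3 equiv), (+)-MIB [(2R)-3-exo-morpholinoisoborneol, 8 mol %], hexanes/PhMe, 0 °C; then MeOH; then Bu4NF (1 M in THF), 0 °C to rt, same flask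
Reagents that add atoms: diethylzinc, CC[Zn]CC
Why: Amino alcohol-catalysed enantioselective diethylzinc addition (Noyori type) delivers ethyl to the Re face of the α-methyl enal under catalyst control (the same sense that gives (R)-1-phenylpropan-1-ol from PhCHO), setting C3 as R, after which methanol frees the alcohol and fluoride cleaves the silyl ether without touching the alkenes or the other stereocentres.

**Compound list**
1 | propanal | CCC=O | starting material
2 | potassium (E)-styryltrifluoroborate | [K+].F[B-](F)(F)/C=C/c1ccccc1 | starting material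
3 | (2S,3E)-2-methyl-4-phenylbut-3-enal | O=C[C@@H](C)/C=C/c1ccccc1 | intermediate
4 | 2-(triphenylphosphoranylidene)propanal | CC(C=O)=P(c1ccccc1)(c1ccccc1)c1ccccc1 | starting material
5 | (2E,4S,5E)-2,4-dimethyl-6-phenylhexa-2,5-dienal | O=C/C(C)=C/[C@@H](C)/C=C/c1ccccc1 | intermediate
6 | (2E,4E,6S,7E)-2,4,6-trimethyl-8-phenylocta-2,4,7-trienal | O=C/C(C)=C/C(C)=C/[C@@H](C)/C=C/c1ccccc1 | intermediate
7 | (E)-2-methylpent-2-enal | CC/C=C(\C)C=O | starting material
8 | triethyl{[(1E,3E)-2-methylpenta-1,3-dien-1-yl]oxy}silane | C/C=C/C(C)=C/O[Si](CC)(CC)CC | intermediate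
9 | (2E,4S,5R,6E,8E,10S,11E)-2,4,6,8,10-pentamethyl-12-phenyl-5-(triethylsilyloxy)dodeca-2,6,8,11-tetraenal | O=C/C(C)=C/[C@H](C)[C@@H](O[Si](CC)(CC)CC)/C(C)=C/C(C)=C/[C@@H](C)/C=C/c1ccccc1 | intermediate
10 | ethyl{[(3R,4E,6S,7R,8E,10E,12S,13E)-4,6,8,10,12-pentamethyl-14-phenyl-7-(triethylsilyloxy)tetradeca-4,8,10,13-tetraen-3-yl]oxy}zinc | CC[C@@H](O[Zn]CC)/C(C)=C/[C@H](C)[C@@H](O[Si](CC)(CC)CC)/C(C)=C/C(C)=C/[C@@H](C)/C=C/c1ccccc1 | intermediate
11 | (3R,4E,6S,7R,8E,10E,12S,13E)-4,6,8,10,12-pentamethyl-14-phenyl-7-(triethylsilyloxy)tetradeca-4,8,10,13-tetraen-3-ol | CC[C@@H](O)/C(C)=C/[C@H](C)[C@@H](O[Si](CC)(CC)CC)/C(C)=C/C(C)=C/[C@@H](C)/C=C/c1ccccc1 | intermediate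
12 | (3R,4E,6S,7R,8E,10E,12S,13E)-4,6,8,10,12-pentamethyl-14-phenyltetradeca-4,8,10,13-tetraene-3,7-diol | CC[C@@H](O)/C(C)=C/[C@H](C)[C@@H](O)/C(C)=C/C(C)=C/[C@@H](C)/C=C/c1ccccc1 | target

**Step count**
Total steps: 6. Longest linear sequence: 5 steps (steps 1, 2, 3, 5 and 6, from propanal).

**Three steps most likely to fail**

Step 5 (the proposed new reaction). The risks are [4+2] cycloaddition of the silyloxydiene with the activated dienal, anti or wrong-face addition, a second addition of 8 to product 9, and loss of the C12 proton from the silylated dienal. The fallback uses known auxiliary chemistry and sets out from 6. An Evans syn-aldol with (R)-4-benzyl-3-propanoyl-1,3-oxazolidin-2-one (Bu2BOTf, Et3N, CH2Cl2, −78 to 0 °C) gives (4R)-4-benzyl-3-[(2R,3R,4E,6E,8S,9E)-3-hydroxy-2,4,6,8-tetramethyl-10-phenyldeca-4,6,9-trienoyl]-1,3-oxazolidin-2-one F3. Transamidation with MeNH(OMe)·HCl and AlMe3 gives (2R,3R,4E,6E,8S,9E)-3-hydroxy-N-methoxy-N,2,4,6,8-pentamethyl-10-phenyldeca-4,6,9-trienamide F4. TESOTf and 2,6-lutidine give its triethylsilyl ether, (2R,3R,4E,6E,8S,9E)-N-methoxy-N,2,4,6,8-pentamethyl-10-phenyl-3-(triethylsilyloxy)deca-4,6,9-trienamide F5. Reduction with (i-Bu)2AlH in THF at −78 °C gives (2R,3R,4E,6E,8S,9E)-2,4,6,8-tetramethyl-10-phenyl-3-(triethylsilyloxy)deca-4,6,9-trienal F6. A Wittig reaction of F6 with 4 in PhMe at 80 °C comes back to the route at 9.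

Step 2 (Wittig on the racemisation- and isomerisation-prone α-vinyl aldehyde at 60 °C). The fallback sets out from 3 and olefinates at the ester oxidation level at 0 °C to room temperature with ethyl 2-(triphenylphosphoranylidene)propanoate in CH2Cl2, giving ethyl (2E,4S,5E)-2,4-dimethyl-6-phenylhexa-2,5-dienoate F1. Reduction with (i-Bu)2AlH in CH2Cl2 at −78 °C gives (2E,4S,5E)-2,4-dimethyl-6-phenylhexa-2,5-dien-1-ol F2. Oxidation of F2 with MnO2 in CH2Cl2 comes back to the route at 5.

Step 6 (catalyst control at C3 on a hindered enal, with quench and desilylation in one flask). The fallback sets the centre by reduction instead of alkylation and sets out from 9. Addition of EtMgBr in THF at −78 °C gives the C3-epimeric mixture (3RS,4E,6S,7R,8E,10E,12S,13E)-4,6,8,10,12-pentamethyl-14-phenyl-7-(triethylsilyloxy)tetradeca-4,8,10,13-tetraen-3-ol F7. Dess–Martin periodinane with NaHCO3 in CH2Cl2 gives the enone (4E,6S,7R,8E,10E,12S,13E)-4,6,8,10,12-pentamethyl-14-phenyl-7-(triethylsilyloxy)tetradeca-4,8,10,13-tetraen-3-one F8. Corey–Bakshi–Shibata reduction with (S)-2-methyl-CBS-oxazaborolidine (20 mol %) and catecholborane in PhMe at −78 °C comes back to the route at 11, here isolated, which Bu4NF in THF converts into 12 as in the last stage of step 6.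

**Further compounds**
F1 | step 2 | ethyl (2E,4S,5E)-2,4-dimethyl-6-phenylhexa-2,5-dienoate | CCOC(=O)/C(C)=C/[C@@H](C)/C=C/c1ccccc1
F2 | step 2 | (2E,4S,5E)-2,4-dimethyl-6-phenylhexa-2,5-dien-1-ol | OC/C(C)=C/[C@@H](C)/C=C/c1ccccc1
F3 | step 5 | (4R)-4-benzyl-3-[(2R,3R,4E,6E,8S,9E)-3-hydroxy-2,4,6,8-tetramethyl-10-phenyldeca-4,6,9-trienoyl]-1,3-oxazolidin-2-one | O=C1OC[C@@H](Cc2ccccc2)N1C(=O)[C@H](C)[C@@H](O)/C(C)=C/C(C)=C/[C@@H](C)/C=C/c1ccccc1
F4 | step 5 | (2R,3R,4E,6E,8S,9E)-3-hydroxy-N-methoxy-N,2,4,6,8-pentamethyl-10-phenyldeca-4,6,9-trienamide | CON(C)C(=O)[C@H](C)[C@@H](O)/C(C)=C/C(C)=C/[C@@H](C)/C=C/c1ccccc1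
F5 | step 5 | (2R,3R,4E,6E,8S,9E)-N-methoxy-N,2,4,6,8-pentamethyl-10-phenyl-3-(triethylsilyloxy)deca-4,6,9-trienamide | CON(C)C(=O)[C@H](C)[C@@H](O[Si](CC)(CC)CC)/C(C)=C/C(C)=C/[C@@H](C)/C=C/c1ccccc1
F6 | step 5 | (2R,3R,4E,6E,8S,9E)-2,4,6,8-tetramethyl-10-phenyl-3-(triethylsilyloxy)deca-4,6,9-trienal | O=C[C@H](C)[C@@H](O[Si](CC)(CC)CC)/C(C)=C/C(C)=C/[C@@H](C)/C=C/c1ccccc1
F7 | step 6 | (3RS,4E,6S,7R,8E,10E,12S,13E)-4,6,8,10,12-pentamethyl-14-phenyl-7-(triethylsilyloxy)tetradeca-4,8,10,13-tetraen-3-ol | CCC(O)/C(C)=C/[C@H](C)[C@@H](O[Si](CC)(CC)CC)/C(C)=C/C(C)=C/[C@@H](C)/C=C/c1ccccc1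
F8 | step 6 | (4E,6S,7R,8E,10E,12S,13E)-4,6,8,10,12-pentamethyl-14-phenyl-7-(triethylsilyloxy)tetradeca-4,8,10,13-tetraen-3-one | CCC(=O)/C(C)=C/[C@H](C)[C@@H](O[Si](CC)(CC)CC)/C(C)=C/C(C)=C/[C@@H](C)/C=C/c1ccccc1
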